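**Plan**

1. Numbering (longipinane): C1 ketone, C2=C3 (methyl on C3), C4 and C11 the cyclobutane CH carbons flanking the enone, C5, C6 (CMe2), C7–C9 the three oxygenated carbons, C10 the quaternary carbon.
2. Retrosynthesis: the three esters come off first; the C8/C9 diol goes back to a C8=C9 alkene; the enone ring is cut at C1–C11 and C2=C3 together (a phosphonoacetyl unit joined to a cyclobutyl radical at C11 and condensed with the C3 ketone on C4); the seven-membered ring is cut at C8–C9 (aldol); the cyclobutane is cut at one bond to C5 and one to C10 (crossed [2+2]).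
3. Forward: cyclobutane first, by intramolecular enone–alkene photocycloaddition to a bicyclo[2.1.1]hexanone whose two-carbon bridge is a temporary clamp; retro-aldol opening with methylation; seven-membered ring by aldol condensation; meso anhydride 14; six-membered enone ring last.
4. Stereochemistry: the cis-1,3 pairs on the cyclobutane come from the bicyclic photoadduct and from epimerization into the meso anhydride; the absolute configuration is set at C7 by CBS reduction of meso enone 14; a ligand-controlled methylation of the anhydride decides which cyclobutane carbon becomes C4; C8 and C9 follow from osmylation anti to the C7 hydroxyl.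
5. Enabling feature: in bicyclo[4.1.1]octene 17 the cyclobutane carbons C4 and C11 are 1,3-related and their substituents anti to the four-carbon bridge converge, so an acyl unit delivered to a radical at C11 (from the carboxyl that had kept the system meso) can condense only with the C3 ketone on C4.

Key step: step 14

Remark: compounds 8–10 and 13 are carried as stereoisomer mixtures (racemic where chiral) at centres that are later erased or equilibrated, and all material converges at meso anhydride 14, so their SMILES leave these centres open; in the bicyclo[4.1.1]octenes 13–17 and 20, C1, C2=C3, C4, C5, C6, C7 and C8 are the later C10, C9=C8, C7, C6, C5, C11 and C4.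

**Route**

Step 1
Reactants: 1 mesaconic acid
Product: 2 (2E)-4-methoxy-2-methyl-4-oxobut-2-enoic acid (mesaconic acid 4-methyl ester)
Conditions: MeOH (excess), H2SO4 (cat.), rt → 40 °C, stopped at the monoester
Reagents that add atoms: methanol, CO
Why: Fischer esterification should take the unhindered carboxyl on the CH= carbon much faster than the carboxyl on the methyl-bearing carbon, leaving the acid that is needed for acylation free.

Step 2
Reactants: 2 (2E)-4-methoxy-2-methyl-4-oxobut-2-enoic acid; 3 S-ethyl propanethioate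
Product: 5 methyl (2E)-6-(ethylsulfanyl)-3,5-dimethyl-4,6-dioxohex-2-enoate (racemic), via acid chloride 4 (not isolated)
Conditions: (COCl)2, DMF (cat.), CH2Cl2, 0 °C → rt, evaporate; then 3, MgBr2·OEt2, i-Pr2NEt, CH2Cl2, 0 °C → rt; aq. HCl
Reagents that add atoms: none
Why: Claisen-type C-acylation of the thioester under soft enolization (magnesium enolate, amine base) should give the β-keto thioester without conjugate addition to the unsaturated ester.

Step 3
Reactants: 5 methyl (2E)-6-(ethylsulfanyl)-3,5-dimethyl-4,6-dioxohex-2-enoate; 6 methyl propiolate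
Product: 7 dimethyl (2E)-5-[(ethylsulfanyl)carbonyl]-3,5-dimethyl-4-oxoocta-2,6-dienedioate (racemic, 6E/6Z mixture)
Conditions: N-methylmorpholine (10 mol%), CH2Cl2, 0 °C → rt
Reagents that add atoms: none
Why: base-catalysed Michael addition of the doubly activated methine to the propiolate should give the α-vinylated quaternary β-keto thioester; the new alkene geometry and the quaternary centre do not matter because both are erased later.

Step 4
Reactants: 7 dimethyl (2E)-5-[(ethylsulfanyl)carbonyl]-3,5-dimethyl-4-oxoocta-2,6-dienedioate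
Product: 8 dimethyl 3-[(ethylsulfanyl)carbonyl]-1,3-dimethyl-2-oxobicyclo[2.1.1]hexane-5,6-dicarboxylate (racemic, epimers at C3, C5 and C6)
Conditions: hν (350–366 nm), MeCN (0.01 M), degassed, rt
Reagents that add atoms: none
Why: intramolecular enone–alkene [2+2] photocycloaddition of a 1,5-dien-3-one should close in the crossed sense by the rule of five (first bond C2–C6 of the chain, giving the two carbonyl-stabilized radicals), so that the two bridgeheads, the later C10 and C5, are necessarily cis on the new cyclobutane.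

Step 5
Reactants: 8 dimethyl 3-[(ethylsulfanyl)carbonyl]-1,3-dimethyl-2-oxobicyclo[2.1.1]hexane-5,6-dicarboxylate
Product: 9 dimethyl 3-[(ethylsulfanyl)carbonyl]-2-hydroxy-1,3-dimethylbicyclo[2.1.1]hexane-5,6-dicarboxylate (stereoisomer mixture)
Conditions: NaBH4, MeOH–THF, −40 °C; aq. NH4Cl
Reagents that add atoms: none
Why: borohydride reduction of the strained ring ketone should be much faster at low temperature than attack on the thioester or the esters, and the carbinol configuration is irrelevant.

Step 6
Reactants: 9 dimethyl 3-[(ethylsulfanyl)carbonyl]-2-hydroxy-1,3-dimethylbicyclo[2.1.1]hexane-5,6-dicarboxylate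
Product: 11 dimethyl 2-formyl-2-methyl-4-[1-(ethylsulfanyl)-2-methyl-1-oxopropan-2-yl]cyclobutane-1,3-dicarboxylate (meso isomer: formyl and side chain cis; both CO2Me on the other face), via potassium thioester enolate 10 (not isolated)
Conditions: KN(SiMe3)2 (1.05 equiv), THF, −78 → −20 °C; MeI (3 equiv), −20 → 0 °C; then DBU (cat.), CH2Cl2, rt
Reagents that add atoms: iodomethane, CI
Why: strain-driven retro-aldol fragmentation of the potassium alkoxide opens the two-carbon bridge to the non-enolizable aldehyde and a thioester enolate, whose C-methylation (enolate alkylation) builds the gem-dimethyl carbon, while DBU should equilibrate the two ester-bearing carbons to the all-equatorial meso cyclobutane.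

Step 7
Reactants: 11 dimethyl 2-formyl-2-methyl-4-[1-(ethylsulfanyl)-2-methyl-1-oxopropan-2-yl]cyclobutane-1,3-dicarboxylate
Product: 12 dimethyl 2-formyl-2-methyl-4-(2-methyl-3-oxobutan-2-yl)cyclobutane-1,3-dicarboxylate (same configuration)
Conditions: MeZnCl (2 equiv), PdCl2(PPh3)2 (5 mol%), THF–toluene, rt
Reagents that add atoms: methylzinc chloride, C[Zn]Cl
Why: Fukuyama coupling (palladium-catalysed ketone synthesis from a thioester and an organozinc) tolerates the aldehyde and the esters and should turn the thioester into the methyl ketone.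

Step 8
Reactants: 12 dimethyl 2-formyl-2-methyl-4-(2-methyl-3-oxobutan-2-yl)cyclobutane-1,3-dicarboxylate
Product: 13 1,5,5-trimethyl-4-oxobicyclo[4.1.1]oct-2-ene-7,8-dicarboxylic acid (C7/C8 epimer mixture)
Conditions: KOH (6 equiv), MeOH–H2O, rt → 60 °C; then aq. HCl to pH 2
Reagents that add atoms: potassium hydroxide, [K+].[OH-]
Why: intramolecular aldol condensation of the methyl ketone (enolizable only at CH3) with the non-enolizable aldehyde held cis-1,3 on the cyclobutane should close the seven-membered enone, while hydroxide saponifies the two methyl esters.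

Step 9
Reactants: 13 1,5,5-trimethyl-4-oxobicyclo[4.1.1]oct-2-ene-7,8-dicarboxylic acid
Product: 14 1,5,5-trimethyl-4-oxobicyclo[4.1.1]oct-2-ene-7,8-dicarboxylic anhydride (meso; both carbonyls anti to the C2–C5 bridge)
Conditions: Ac2O, NaOAc (cat.), 120 °C; volatiles removed
Reagents that add atoms: none
Why: anhydride formation under epimerizing conditions (enolization of the mixed anhydrides) should funnel all C7/C8 epimers into the only cyclic anhydride that can form, the meso compound bridging the two anti positions.

Step 10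
Reactants: 14 1,5,5-trimethyl-4-oxobicyclo[4.1.1]oct-2-ene-7,8-dicarboxylic anhydride
Product: 15 (4R)-4-hydroxy-1,5,5-trimethylbicyclo[4.1.1]oct-2-ene-7,8-dicarboxylic anhydride (C8 is the one-carbon bridge on the hydroxyl-bearing face)
Conditions: (S)-2-methyl-CBS-oxazaborolidine (20 mol%), catecholborane (1.5 equiv), toluene, −78 °C; pH 7 buffer
Reagents that add atoms: none
Why: Corey–Bakshi–Shibata reduction should distinguish the enantiotopic faces of the ketone of the meso enone (tert-alkyl side as the large group, alkenyl side as the small one, which by the usual model calls for the (S)-catalyst) and so set the later C7 and the absolute configuration, the activated ketone reacting faster than the anhydride.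

Step 11
Reactants: 15 (4R)-4-hydroxy-1,5,5-trimethylbicyclo[4.1.1]oct-2-ene-7,8-dicarboxylic anhydride
Product: 16 (4R)-8-acetyl-4-hydroxy-1,5,5-trimethylbicyclo[4.1.1]oct-2-ene-7-carboxylic acid (acetyl and carboxyl anti to the four-carbon bridge)
Conditions: MeZnCl (3 equiv), [Rh(cod)Cl]2 (4 mol%), t-BuPHOX (8 mol%, the enantiomer that selects the C8 carbonyl), THF, 0 °C → rt; aq. HCl
Reagents that add atoms: methylzinc chloride, C[Zn]Cl
Why: rhodium-catalysed alkylative desymmetrization of a cyclic anhydride with an organozinc reagent should, under ligand control, deliver methyl to the carbonyl on C8 (the bridge carbon on the hydroxyl-bearing face), giving the methyl ketone and leaving the C7 carboxyl free.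

Step 12
Reactants: 16 (4R)-8-acetyl-4-hydroxy-1,5,5-trimethylbicyclo[4.1.1]oct-2-ene-7-carboxylic acid
Product: 17 1,3-dioxoisoindolin-2-yl (4R)-8-acetyl-4-hydroxy-1,5,5-trimethylbicyclo[4.1.1]oct-2-ene-7-carboxylate
Conditions: N-hydroxyphthalimide, N,N′-diisopropylcarbodiimide, DMAP (cat.), CH2Cl2, 0 °C → rt
Reagents that add atoms: N-hydroxyphthalimide, ON1C(=O)c2ccccc2C1=O
Why: carbodiimide esterification gives the redox-active ester, the hindered neopentyl-type hydroxyl being far less reactive than N-hydroxyphthalimide.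

Step 13
Reactants: 18 2-(diethoxyphosphoryl)acetic acid
Product: 19 S-(pyridin-2-yl) 2-(diethoxyphosphoryl)ethanethioate
Conditions: 2,2′-dipyridyl disulfide, PPh3, CH2Cl2, rt
Reagents that add atoms: 2,2′-dipyridyl disulfide, c1ccc(SSc2ccccn2)nc1
Why: Mukaiyama redox condensation (phosphine and disulfide) gives the 2-pyridyl thioester that serves as the acyl donor in the next step.

Step 14
Reactants: 17 1,3-dioxoisoindolin-2-yl (4R)-8-acetyl-4-hydroxy-1,5,5-trimethylbicyclo[4.1.1]oct-2-ene-7-carboxylate; 19 S-(pyridin-2-yl) 2-(diethoxyphosphoryl)ethanethioate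
Product: 21 7-hydroxylongipina-2,8-dien-1-one, via β-ketophosphonate 20 (not isolated)
Conditions: NiBr2(dme) (10 mol%), 4,4′-di-tert-butyl-2,2′-bipyridine (10 mol%), Zn powder (2 equiv), 19 (1.5 equiv), DMA–THF, rt; then DBU (4 equiv), 50 °C
Reagents that add atoms: none
Why: Zerovalent nickel inserts into the C–S bond of 19 while single-electron reduction of 17 releases CO2 and a secondary cyclobutyl radical at C11, which is captured at nickel and gives the C1–C11 bond of 20 by reductive elimination; DBU then forms the zinc-bound phosphonate carbanion at C2, which adds to the C3 ketone and collapses through the oxaphosphetane to C2=C3. The closest known reactions are the nickel-catalysed decarboxylative cross-electrophile ketone synthesis from N-hydroxyphthalimide esters and 2-pyridyl thioesters and the intramolecular Horner–Wadsworth–Emmons cyclization of a β-ketophosphonate onto a ketone. The six-membered enone ring (C1, C2, C3, C4, C11 and one further cyclobutane carbon) closes by 6-exo-trig attack of C2 on the C3 carbonyl across the 1,3-positions of the cyclobutane, which completes the bicyclo[3.1.1]heptenone and the tricyclic skeleton. C11 and C4 are both α to a ketone and epimerizable, and only the epimer with both acyl groups anti to the four-carbon bridge can bridge, so both configurations are fixed by the ring that forms. The step needs cross-selectivity (alkyl radical with acyl–nickel, not homocoupling), which rests on the different ways the two electrophiles are activated, and regioselective condensation, which the phosphonate secures by making C2 the only nucleophilic carbon and the C3 ketone the only carbonyl within reach.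

Step 15
Reactants: 21 7-hydroxylongipina-2,8-dien-1-one
Product: 22 7,8,9-trihydroxylongipin-2-en-1-one (ring configuration of the target)
Conditions: OsO4 (5 mol%), N-methylmorpholine N-oxide (1.5 equiv), acetone–H2O, 0 °C → rt
Reagents that add atoms: osmium tetroxide, O=[Os](=O)(=O)=O (catalytic oxygen carrier); N-methylmorpholine N-oxide, C[N+]1([O-])CCOCC1; water, O
Why: catalytic osmium tetroxide dihydroxylation should take the electron-richer disubstituted C8=C9 alkene rather than the enone alkene and add anti to the allylic C7 hydroxyl (the usual sense for allylic alcohols), giving the C8/C9 cis-diol trans to the C7 oxygen.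

Step 16
Reactants: 22 7,8,9-trihydroxylongipin-2-en-1-one
Product: 23 8-acetoxy-7,9-dihydroxylongipin-2-en-1-one
Conditions: Ac2O (1.05 equiv), 2,4,6-collidine, CH2Cl2, −20 °C
Reagents that add atoms: acetic anhydride, CC(=O)OC(C)=O
Why: sterically controlled acylation should take the central C8 hydroxyl first, because the C7 and C9 hydroxyls each sit next to a quaternary carbon.

Step 17
Reactants: 23 8-acetoxy-7,9-dihydroxylongipin-2-en-1-one; 24 angelic acid
Product: 26 8-acetoxy-7,9-bis(angeloyloxy)longipin-2-en-1-one (the target), via mixed anhydride 25 (not isolated)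
Conditions: 24 (6 equiv), 2,4,6-trichlorobenzoyl chloride (6 equiv), Et3N, toluene, rt; then 23, toluene, 80 °C
Reagents that add atoms: none
Why: Yamaguchi-type esterification through the angelic 2,4,6-trichlorobenzoic mixed anhydride, run without a nucleophilic catalyst, is meant to acylate both hindered secondary hydroxyls while keeping the Z geometry of the angelate.

**Compound list**

1 | mesaconic acid, (2E)-2-methylbut-2-enedioic acid | OC(=O)/C=C(\C)C(=O)O | starting material
2 | (2E)-4-methoxy-2-methyl-4-oxobut-2-enoic acid | COC(=O)/C=C(\C)C(=O)O | intermediate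
3 | S-ethyl propanethioate | CCC(=O)SCC | starting material
4 | methyl (2E)-4-chloro-3-methyl-4-oxobut-2-enoate | COC(=O)/C=C(\C)C(=O)Cl | intermediate (not isolated)
5 | methyl (2E)-6-(ethylsulfanyl)-3,5-dimethyl-4,6-dioxohex-2-enoate, racemic | COC(=O)/C=C(\C)C(=O)C(C)C(=O)SCC | intermediate
6 | methyl propiolate | C#CC(=O)OC | starting material
7 | dimethyl (2E)-5-[(ethylsulfanyl)carbonyl]-3,5-dimethyl-4-oxoocta-2,6-dienedioate, racemic, 6E/6Z mixture | COC(=O)/C=C(\C)C(=O)C(C)(C(=O)SCC)C=CC(=O)OC | intermediate
8 | dimethyl 3-[(ethylsulfanyl)carbonyl]-1,3-dimethyl-2-oxobicyclo[2.1.1]hexane-5,6-dicarboxylate, racemic, epimers at C3, C5, C6 | COC(=O)C1C2(C)C(=O)C(C)(C(=O)SCC)C1C2C(=O)OC | intermediate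
9 | dimethyl 3-[(ethylsulfanyl)carbonyl]-2-hydroxy-1,3-dimethylbicyclo[2.1.1]hexane-5,6-dicarboxylate, stereoisomer mixture | COC(=O)C1C2(C)C(O)C(C)(C(=O)SCC)C1C2C(=O)OC | intermediate
10 | potassium enolate of S-ethyl 2-[3-formyl-2,4-bis(methoxycarbonyl)-3-methylcyclobutyl]propanethioate, formyl and side chain cis, ester-bearing carbons open | O=C[C@@]1(C)C(C(=O)OC)[C@@H](C(C)=C([O-])SCC)C1C(=O)OC.[K+] | intermediate (not isolated)
11 | dimethyl 2-formyl-2-methyl-4-[1-(ethylsulfanyl)-2-methyl-1-oxopropan-2-yl]cyclobutane-1,3-dicarboxylate, meso; formyl and side chain cis, both CO2Me on the other face | O=C[C@@]1(C)[C@H](C(=O)OC)[C@@H](C(C)(C)C(=O)SCC)[C@@H]1C(=O)OC | intermediate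
12 | dimethyl 2-formyl-2-methyl-4-(2-methyl-3-oxobutan-2-yl)cyclobutane-1,3-dicarboxylate, meso, same configuration | O=C[C@@]1(C)[C@H](C(=O)OC)[C@@H](C(C)(C)C(C)=O)[C@@H]1C(=O)OC | intermediate
13 | 1,5,5-trimethyl-4-oxobicyclo[4.1.1]oct-2-ene-7,8-dicarboxylic acid, C7/C8 epimer mixture | O=C1C=CC2(C)C(C(=O)O)C(C1(C)C)C2C(=O)O | intermediate
14 | 1,5,5-trimethyl-4-oxobicyclo[4.1.1]oct-2-ene-7,8-dicarboxylic anhydride, meso, carbonyls anti to the C2–C5 bridge | O=C1C=C[C@@]2(C)[C@@H]3C(=O)OC(=O)[C@H]2[C@@H]3C1(C)C | intermediate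
15 | (4R)-4-hydroxy-1,5,5-trimethylbicyclo[4.1.1]oct-2-ene-7,8-dicarboxylic anhydride, hydroxyl on the face of C8 | O[C@@H]1C=C[C@@]2(C)[C@@H]3C(=O)OC(=O)[C@H]2[C@@H]3C1(C)C | intermediate
16 | (4R)-8-acetyl-4-hydroxy-1,5,5-trimethylbicyclo[4.1.1]oct-2-ene-7-carboxylic acid, acetyl and carboxyl anti to the four-carbon bridge | O[C@@H]1C=C[C@@]2(C)[C@H](C(=O)O)[C@@H](C1(C)C)[C@@H]2C(C)=O | intermediate
17 | 1,3-dioxoisoindolin-2-yl ester of 16 | O[C@@H]1C=C[C@@]2(C)[C@H](C(=O)ON3C(=O)c4ccccc4C3=O)[C@@H](C1(C)C)[C@@H]2C(C)=O | intermediate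
18 | 2-(diethoxyphosphoryl)acetic acid | CCOP(=O)(CC(=O)O)OCC | starting material
19 | S-(pyridin-2-yl) 2-(diethoxyphosphoryl)ethanethioate | CCOP(=O)(CC(=O)Sc1ccccn1)OCC | intermediate
20 | diethyl {2-[(4R)-8-acetyl-4-hydroxy-1,5,5-trimethylbicyclo[4.1.1]oct-2-en-7-yl]-2-oxoethyl}phosphonate | O[C@@H]1C=C[C@@]2(C)[C@H](C(=O)CP(=O)(OCC)OCC)[C@@H](C1(C)C)[C@@H]2C(C)=O | intermediate (not isolated)
21 | 7-hydroxylongipina-2,8-dien-1-one (5-hydroxy-2,6,6,9-tetramethyltricyclo[5.4.0.0^{2,8}]undeca-3,9-dien-11-one), ring configuration of the target | O[C@@H]1C=C[C@@]2(C)[C@@H]3C(=O)C=C(C)[C@H]2[C@@H]3C1(C)C | intermediate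
22 | 7,8,9-trihydroxylongipin-2-en-1-one, (1R,2R,3S,4R,5S,7S,8R)-3,4,5-trihydroxy-2,6,6,9-tetramethyltricyclo[5.4.0.0^{2,8}]undec-9-en-11-one | O[C@@H]1[C@@H](O)[C@@H](O)[C@@]2(C)[C@@H]3C(=O)C=C(C)[C@H]2[C@@H]3C1(C)C | intermediate
23 | 8-acetoxy-7,9-dihydroxylongipin-2-en-1-one | O[C@@H]1[C@@H](OC(C)=O)[C@@H](O)[C@@]2(C)[C@@H]3C(=O)C=C(C)[C@H]2[C@@H]3C1(C)C | intermediate
24 | angelic acid, (2Z)-2-methylbut-2-enoic acid | C/C=C(/C)C(=O)O | starting material
25 | angelic 2,4,6-trichlorobenzoic anhydride | C/C=C(/C)C(=O)OC(=O)c1c(Cl)cc(Cl)cc1Cl | intermediate (not isolated)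
26 | (1R,2R,3S,4R,5S,7S,8R)-4-acetoxy-2,6,6,9-tetramethyl-11-oxotricyclo[5.4.0.0^{2,8}]undec-9-ene-3,5-diyl bis[(2Z)-2-methylbut-2-enoate] | C/C=C(/C)C(=O)O[C@@H]1[C@@H](OC(C)=O)[C@@H](OC(=O)/C(C)=C\C)[C@@]2(C)[C@@H]3C(=O)C=C(C)[C@H]2[C@@H]3C1(C)C | target

**Step count and risks**

Total step count: 17. Longest linear sequence: 16 (steps 1–12 and 14–17); step 13 is a one-step side branch.

Steps most likely to fail:

1. Step 14. The hindered cyclobutyl radical may be reduced or dimerize before the acyl–nickel species intercepts it, or the phosphonate may fail to close the ring. The fallback sets out from 17 and returns at 21. Nickel-catalysed decarboxylative alkenylation of 17 with (1-ethoxyvinyl)zinc chloride (Ni(acac)2, 2,2′-bipyridine, THF–DMF, rt) should give the enol ether 8-acetyl-7-(1-ethoxyvinyl)-4-hydroxy-1,5,5-trimethylbicyclo[4.1.1]oct-2-ene F1, in which the two-carbon unit is now the nucleophile. BF3·OEt2 in CH2Cl2 at −78 °C should then bring about the intramolecular Mukaiyama-type aldol addition of the enol ether carbon to the C3 ketone and give, after aqueous work-up, the ketol 3,7-dihydroxylongipin-8-en-1-one F2. DBU in toluene at 60 °C dehydrates F2 through the C2 enolate to 21.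

2. Step 6. The aldehyde–enolate pair may recombine or oligomerize, or the thioester enolate may lose ethanethiolate, before it is methylated. The fallback sets out from 9 and returns at 11. Fragmentation under proton-transfer conditions (KOt-Bu 10 mol%, t-BuOH–THF, 0 °C) quenches the enolate as it forms and gives dimethyl 4-[1-(ethylsulfanyl)-1-oxopropan-2-yl]-2-formyl-2-methylcyclobutane-1,3-dicarboxylate F3. The aldehyde is masked as the dimethyl acetal dimethyl 2-(dimethoxymethyl)-4-[1-(ethylsulfanyl)-1-oxopropan-2-yl]-2-methylcyclobutane-1,3-dicarboxylate F4 (HC(OMe)3, MeOH, PPTS). Selective enolization of the more acidic thioester α-CH (LiN(SiMe3)2, THF, −78 °C) and methylation with MeI give dimethyl 2-(dimethoxymethyl)-4-[1-(ethylsulfanyl)-2-methyl-1-oxopropan-2-yl]-2-methylcyclobutane-1,3-dicarboxylate F5. Acetal hydrolysis (aqueous TFA, CH2Cl2, 0 °C) and DBU equilibration return 11.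

3. Step 11. The catalyst may discriminate poorly between the two diastereotopic anhydride carbonyls, or the organozinc may be consumed by the free hydroxyl. The fallback sets out from 15 and returns at 16. Cinchona-alkaloid-mediated methanolysis of 15 (quinidine or quinine, whichever sends methanol to the C7 carbonyl; MeOH, toluene, −55 °C) should give the hemiester (4R)-4-hydroxy-7-(methoxycarbonyl)-1,5,5-trimethylbicyclo[4.1.1]oct-2-ene-8-carboxylic acid F6. The free acid is converted into the thioester methyl (4R)-8-[(ethylsulfanyl)carbonyl]-4-hydroxy-1,5,5-trimethylbicyclo[4.1.1]oct-2-ene-7-carboxylate F7 (EtSH, EDC, DMAP, CH2Cl2). Fukuyama coupling (MeZnCl, PdCl2(PPh3)2, THF) gives the keto ester methyl (4R)-8-acetyl-4-hydroxy-1,5,5-trimethylbicyclo[4.1.1]oct-2-ene-7-carboxylate F8, and saponification (LiOH, THF–H2O) gives 16.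

**Further compounds**

F1 | step 14 | 8-acetyl-7-(1-ethoxyvinyl)-4-hydroxy-1,5,5-trimethylbicyclo[4.1.1]oct-2-ene | O[C@@H]1C=C[C@@]2(C)[C@H](C(=C)OCC)[C@@H](C1(C)C)[C@@H]2C(C)=O
F2 | step 14 | 3,7-dihydroxylongipin-8-en-1-one (C3 epimers) | O[C@@H]1C=C[C@@]2(C)[C@@H]3C(=O)CC(C)(O)[C@H]2[C@@H]3C1(C)C
F3 | step 6 | dimethyl 4-[1-(ethylsulfanyl)-1-oxopropan-2-yl]-2-formyl-2-methylcyclobutane-1,3-dicarboxylate (side-chain epimers) | O=C[C@@]1(C)[C@H](C(=O)OC)[C@@H](C(C)C(=O)SCC)[C@@H]1C(=O)OC
F4 | step 6 | dimethyl 2-(dimethoxymethyl)-4-[1-(ethylsulfanyl)-1-oxopropan-2-yl]-2-methylcyclobutane-1,3-dicarboxylate | COC(OC)[C@@]1(C)[C@H](C(=O)OC)[C@@H](C(C)C(=O)SCC)[C@@H]1C(=O)OC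
F5 | step 6 | dimethyl 2-(dimethoxymethyl)-4-[1-(ethylsulfanyl)-2-methyl-1-oxopropan-2-yl]-2-methylcyclobutane-1,3-dicarboxylate | COC(OC)[C@@]1(C)[C@H](C(=O)OC)[C@@H](C(C)(C)C(=O)SCC)[C@@H]1C(=O)OC
F6 | step 11 | (4R)-4-hydroxy-7-(methoxycarbonyl)-1,5,5-trimethylbicyclo[4.1.1]oct-2-ene-8-carboxylic acid | O[C@@H]1C=C[C@@]2(C)[C@H](C(=O)OC)[C@@H](C1(C)C)[C@@H]2C(=O)O
F7 | step 11 | methyl (4R)-8-[(ethylsulfanyl)carbonyl]-4-hydroxy-1,5,5-trimethylbicyclo[4.1.1]oct-2-ene-7-carboxylate | O[C@@H]1C=C[C@@]2(C)[C@H](C(=O)OC)[C@@H](C1(C)C)[C@@H]2C(=O)SCC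
F8 | step 11 | methyl (4R)-8-acetyl-4-hydroxy-1,5,5-trimethylbicyclo[4.1.1]oct-2-ene-7-carboxylate | O[C@@H]1C=C[C@@]2(C)[C@H](C(=O)OC)[C@@H](C1(C)C)[C@@H]2C(C)=O
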